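**Plan**

- Retrosynthesis: cut C12–C13 first (alkylzinc plus an (E)-enol triflate that carries C13–C16), then C4–C5 and C9–C10 of the decalin together in one cationic step, then C9–C11 and C8–C17 (carbocupration of a terminal alkyne), C3=C4 (Z-selective olefination) and C6–C7 (propargylation of geranyl bromide).
- Forward: geranyl bromide is extended to a linear epoxy dienyl allylsilane; ring A and then ring B close in a single operation; C3 is deoxygenated; the C13–C16 unit is joined last and the two silicon-based protecting groups are removed.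
- Enabling feature: ring A (C1–C5, C10) and ring B (C5–C10) are trans-fused and carry quaternary C4 (CH3 and axial CH2OH), the angular CH3 on C10, the equatorial chain on C9 and the exocyclic C8=C17 alkene. This is the imprint of a C3–C4 epoxide, an (E)-C5=C10 alkene and a C8=C9 allylsilane folded chair–chair.
- Stereochemistry: absolute configuration comes from Sharpless epoxidation of a (Z)-allylic alcohol with L-(+)-tartrate; C4, C5, C10 and C9 follow by stereospecific relay of epoxide and alkene geometry; the side-chain alkene geometry comes from the (E)-enol triflate, coupled with retention.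

Key step: step 11

Remark: atom numbers are labdane numbers (C1–C20); the target is the ent-labdane (4R,5S,9R,10S) with a CIP-(Z) side-chain alkene, and the acetoxy acid is assumed not to lactonise once isolated in protonated form.

Step 1
Reactants: 1 geranyl bromide; 2 1-(trimethylsilyl)propyne
Product: 4 [(5E)-6,10-dimethylundeca-5,9-dien-1-yn-1-yl](trimethyl)silane, via 3-(trimethylsilyl)prop-2-ynyllithium 3 (not isolated)
Conditions: 2, n-BuLi, THF, −78 → −20 °C; then 1, −78 → 0 °C
Reagents that add atoms: none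
Why: The propargylic lithium reagent, whose silyl group blocks the allenyl terminus, displaces the primary allylic bromide by SN2 (propargylation of an allylic halide) and leaves the (E)-alkene untouched.

Step 2
Reactants: 4
Product: 5 (5E)-9-bromo-6,10-dimethyl-1-(trimethylsilyl)undec-5-en-1-yn-10-ol (racemic)
Conditions: N-bromosuccinimide, THF/H2O (3:1), 0 °C
Reagents that add atoms: N-bromosuccinimide, O=C1CCC(=O)N1Br; water, O
Why: In aqueous THF the terminal isopropylidene is brominated in preference to the internal trisubstituted alkene (position-selective bromohydrin formation of polyprenyl chains) and water opens the bromonium ion at the tertiary carbon; the racemic centre is erased in step 4.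

Step 3
Reactants: 5
Product: 6 2,2-dimethyl-3-[(3E)-3-methyloct-3-en-7-yn-1-yl]oxirane (racemic)
Conditions: K2CO3, MeOH, 25 °C
Reagents that add atoms: none
Why: Carbonate closes the bromohydrin to the epoxide (intramolecular Williamson reaction) and methoxide cleaves the alkynyl C–Si bond in the same operation.

Step 4
Reactants: 6
Product: 8 (4E)-4-methylnon-4-en-8-ynal, via 2,3-diol 7 (not isolated)
Conditions: H5IO6, THF/Et2O, 0 → 25 °C
Reagents that add atoms: none
Why: Periodic acid hydrolyses the trisubstituted epoxide to the glycol and cleaves it (Malaprade glycol cleavage) to the aldehyde and acetone, while the alkene and alkyne are inert.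

Step 5
Reactants: 8; 9 methyl 2-[bis(2,2,2-trifluoroethoxy)phosphoryl]propanoate
Product: 11 methyl (2Z,6E)-2,6-dimethylundeca-2,6-dien-10-ynoate, via potassium phosphonate carbanion 10 (not isolated)
Conditions: 9, KN(SiMe3)2, 18-crown-6, THF, −78 °C; then 8, −78 °C
Reagents that add atoms: none
Why: Still–Gennari olefination: the electron-poor phosphonate eliminates rapidly from the kinetic adduct, so the (Z)-trisubstituted enoate (ester cis to the chain) should predominate, the geometry that later places C19 axial.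

Step 6
Reactants: 11; 12 (trimethylsilyl)methylmagnesium chloride; 13 ethylene oxide
Product: 16 methyl (2Z,6E,10Z)-13-hydroxy-2,6-dimethyl-10-[(trimethylsilyl)methyl]trideca-2,6,10-trienoate, via (trimethylsilyl)methylcopper 14 (not isolated), via alkenylcopper 15 (not isolated)
Conditions: 12, CuBr·SMe2, Et2O/Me2S, −40 → 0 °C; then 11, 0 → 20 °C; then LiC≡C-n-Pr (from pent-1-yne, n-BuLi), DMPU, 13, −40 → 0 °C; aq. NH4Cl
Reagents that add atoms: none
Why: Normant carbocupration: the organocopper adds syn across the terminal alkyne with the silylmethyl group on the internal carbon (C8), and the alkenylcopper, activated as a mixed alkynyl cuprate, opens ethylene oxide with retention, so C11 ends cis to CH2SiMe3 and trans to C7; the hindered trisubstituted enoate is inert to the organocopper.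

Step 7
Reactants: 16
Product: 18 methyl (2Z,6E,10Z)-13-chloro-2,6-dimethyl-10-[(trimethylsilyl)methyl]trideca-2,6,10-trienoate, via mesylate 17 (not isolated)
Conditions: MsCl, Et3N, CH2Cl2, 0 °C; then LiCl, DMF, 25 → 45 °C
Reagents that add atoms: lithium chloride, [Li+].[Cl-]
Why: Mesylation and SN2 displacement by chloride turn C12 into a non-nucleophilic handle that is inert to the Lewis acid of step 11 and reacts only slowly with tin radicals in step 13.

Step 8
Reactants: 18
Product: 19 (2Z,6E,10Z)-13-chloro-2,6-dimethyl-10-[(trimethylsilyl)methyl]trideca-2,6,10-trien-1-ol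
Conditions: i-Bu2AlH, CH2Cl2, −78 °C; aq. KNaC4H4O6
Reagents that add atoms: none
Why: i-Bu2AlH reduces the conjugated ester by 1,2-hydride delivery to the (Z)-allylic alcohol without touching the alkyl chloride or the allylsilane.

Step 9
Reactants: 19
Product: 20 [(2S,3R)-3-{(3E,7Z)-10-chloro-3-methyl-7-[(trimethylsilyl)methyl]deca-3,7-dien-1-yl}-2-methyloxiran-2-yl]methanol
Conditions: Ti(OiPr)4 (cat.), L-(+)-diethyl tartrate (cat.), t-BuOOH, 4 Å molecular sieves, CH2Cl2, −20 °C
Reagents that add atoms: tert-butyl hydroperoxide, CC(C)(C)OO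
Why: Sharpless asymmetric epoxidation: titanium binds the allylic hydroxyl so only the C3=C4 alkene is oxidised, and L-(+)-tartrate directs oxygen to the face that gives the (2S,3R)-epoxy alcohol (C3 R, C4 S), the source of all absolute stereochemistry.

Step 10
Reactants: 20
Product: 21 tert-butyl{[(2S,3R)-3-{(3E,7Z)-10-chloro-3-methyl-7-[(trimethylsilyl)methyl]deca-3,7-dien-1-yl}-2-methyloxiran-2-yl]methoxy}dimethylsilane
Conditions: TBSCl, imidazole, DMF, 25 °C
Reagents that add atoms: tert-butyldimethylsilyl chloride, CC(C)(C)[Si](C)(C)Cl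
Why: Silyl ether formation keeps the primary hydroxyl from binding the Lewis acid or trapping cations in the cascade and protects C19 to the end.

Step 11
Reactants: 21
Product: 22 (1R,2R,4aS,5R,8aS)-1-({[tert-butyl(dimethyl)silyl]oxy}methyl)-5-(2-chloroethyl)-1,4a-dimethyl-6-methylidenedecahydronaphthalen-2-ol
Conditions: MeAlCl2, CH2Cl2, −78 °C; aq. NaHCO3
Reagents that add atoms: none
Why: MeAlCl2 binds the epoxide oxygen, the C5=C10 alkene attacks tertiary C4 anti to the breaking C4–O bond (C4–C5, ring A), the developing C10 cation is captured by C9 of the allylsilane (C9–C10, ring B), and the beta-silyl cation at C8 loses Me3Si to chloride to leave the C8=C17 methylene. The closest known reaction type is the Lewis acid-promoted epoxy-polyene bicyclisation terminated by an allylsilane (biomimetic cation–olefin cyclisation). Ring A closes in a 6-endo mode at both the epoxide and the alkene through a chair, and ring B closes 6-endo-trig onto the allylsilane through a second chair. C4 is inverted, so the epoxide configuration and the (Z)-placed CH2OSi group give the axial C19 substituent; C5 and C10 follow from anti addition across the (E)-alkene (trans fusion); C9 follows from the allylsilane geometry (C11 trans to C7, hence equatorial); C3 is untouched and its equatorial C–O bond selects the enantiomeric fold. The step needs ionisation at C4 rather than C3 (tertiary versus secondary), a concerted opening without a free C4 cation (favoured by the inductively destabilising CH2OSi group and the low temperature), and termination by desilylation rather than proton loss (beta-silicon effect). The C12 chloride cannot trap the cations.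

Step 12
Reactants: 22
Product: 23 O-[(1R,2R,4aS,5R,8aS)-1-({[tert-butyl(dimethyl)silyl]oxy}methyl)-5-(2-chloroethyl)-1,4a-dimethyl-6-methylidenedecahydronaphthalen-2-yl] O-phenyl carbonothioate
Conditions: PhOC(S)Cl, pyridine, DMAP (cat.), CH2Cl2, 25 °C
Reagents that add atoms: O-phenyl chlorothionoformate, S=C(Cl)Oc1ccccc1
Why: DMAP-catalysed acylation of the hindered equatorial C3 hydroxyl installs the radical-labile thionocarbonate.

Step 13
Reactants: 23
Product: 24 tert-butyl{[(1R,4aS,5R,8aS)-5-(2-chloroethyl)-1,4a-dimethyl-6-methylidenedecahydronaphthalen-1-yl]methoxy}dimethylsilane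
Conditions: Bu3SnH, AIBN (cat.), toluene, 90 °C
Reagents that add atoms: none
Why: Barton–McCombie deoxygenation: the stannyl radical adds to C=S, the secondary C3 radical is released and reduced by Bu3SnH, while the primary chloride reacts far more slowly and no stereocentre is touched.

Step 14
Reactants: 24
Product: 25 tert-butyl{[(1R,4aS,5R,8aS)-5-(2-iodoethyl)-1,4a-dimethyl-6-methylidenedecahydronaphthalen-1-yl]methoxy}dimethylsilane
Conditions: NaI, butan-2-one, 80 °C
Reagents that add atoms: sodium iodide, [Na+].[I-]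
Why: Finkelstein exchange (SN2) at the unhindered primary C12 gives the iodide needed for zinc insertion.

Step 15
Reactants: 26 acetoxyacetyl chloride; 27 Meldrum's acid
Product: 28 2-(2,2-dimethyl-4,6-dioxo-1,3-dioxan-5-ylidene)-2-hydroxyethyl acetate
Conditions: pyridine, CH2Cl2, 0 → 25 °C
Reagents that add atoms: none
Why: C-acylation of Meldrum's acid by the acid chloride gives the enolised acyl derivative.

Step 16
Reactants: 28; 29 2-(trimethylsilyl)ethanol
Product: 30 2-(trimethylsilyl)ethyl 4-(acetyloxy)-3-oxobutanoate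
Conditions: toluene, 90 °C
Reagents that add atoms: none
Why: On heating, the acyl Meldrum's acid loses acetone and CO2 to an acylketene, which the alcohol traps as the beta-keto ester.

Step 17
Reactants: 30
Product: 31 2-(trimethylsilyl)ethyl (2E)-4-(acetyloxy)-3-{[(trifluoromethyl)sulfonyl]oxy}but-2-enoate
Conditions: DBU, Tf2O, CH2Cl2, −78 → −20 °C
Reagents that add atoms: trifluoromethanesulfonic anhydride, O=S(=O)(OS(=O)(=O)C(F)(F)F)C(F)(F)F
Why: The enolate formed at C2 with a non-chelating amidine base should be O-sulfonylated from its extended form, which places the triflate trans to the ester ((E)-selective enol triflate formation of a beta-keto ester).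

Step 18
Reactants: 25; 31
Product: 33 2-(trimethylsilyl)ethyl (2Z)-3-[(acetyloxy)methyl]-5-[(1R,4aS,5R,8aS)-5-({[tert-butyl(dimethyl)silyl]oxy}methyl)-5,8a-dimethyl-2-methylidenedecahydronaphthalen-1-yl]pent-2-enoate, via alkylzinc iodide 32 (not isolated)
Conditions: Zn dust (activated), LiCl, THF, 40 °C; then 31, PdCl2(dppf) (cat.), THF, 25 → 45 °C
Reagents that add atoms: none
Why: Negishi coupling: zinc inserts into the primary C–I bond and the alkylzinc couples with the enol triflate with retention of alkene geometry, so C12 ends trans to the ester and CH2OAc cis to it; the ferrocenyl diphosphine suppresses beta-hydride elimination.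

Step 19
Reactants: 33
Product: 34 (2Z)-3-[(acetyloxy)methyl]-5-[(1R,4aS,5R,8aS)-5-(hydroxymethyl)-5,8a-dimethyl-2-methylidenedecahydronaphthalen-1-yl]pent-2-enoic acid
Conditions: Bu4NF, AcOH, THF, 0 → 25 °C; pH 4 buffer
Reagents that add atoms: none
Why: Fluoride cleaves the neopentyl silyl ether and fragments the 2-(trimethylsilyl)ethyl ester to ethene and Me3SiF (fluoride-induced deprotection), while the acetic acid buffer keeps the medium non-basic so that the acetate and the (Z)-acetoxy acid should survive.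

**Compound list**

1 | geranyl bromide, (2E)-1-bromo-3,7-dimethylocta-2,6-diene | CC(C)=CCC/C(C)=C/CBr | starting material
2 | 1-(trimethylsilyl)propyne | CC#C[Si](C)(C)C | starting material
3 | 3-(trimethylsilyl)prop-2-ynyllithium | [Li]CC#C[Si](C)(C)C | intermediate
4 | [(5E)-6,10-dimethylundeca-5,9-dien-1-yn-1-yl](trimethyl)silane | CC(C)=CCC/C(C)=C/CCC#C[Si](C)(C)C | intermediate
5 | (5E)-9-bromo-6,10-dimethyl-1-(trimethylsilyl)undec-5-en-1-yn-10-ol (racemic) | CC(C)(O)C(Br)CC/C(C)=C/CCC#C[Si](C)(C)C | intermediate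
6 | 2,2-dimethyl-3-[(3E)-3-methyloct-3-en-7-yn-1-yl]oxirane (racemic) | CC1(C)OC1CC/C(C)=C/CCC#C | intermediate
7 | (6E)-2,6-dimethylundec-6-en-10-yne-2,3-diol (racemic) | CC(C)(O)C(O)CC/C(C)=C/CCC#C | intermediate
8 | (4E)-4-methylnon-4-en-8-ynal | O=CCC/C(C)=C/CCC#C | intermediate
9 | methyl 2-[bis(2,2,2-trifluoroethoxy)phosphoryl]propanoate | COC(=O)C(C)P(=O)(OCC(F)(F)F)OCC(F)(F)F | starting material
10 | potassium salt of the carbanion of 9 | [K+].COC(=O)[C-](C)P(=O)(OCC(F)(F)F)OCC(F)(F)F | intermediate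
11 | methyl (2Z,6E)-2,6-dimethylundeca-2,6-dien-10-ynoate | C#CCC/C=C(\C)CC/C=C(/C)C(=O)OC | intermediate
12 | (trimethylsilyl)methylmagnesium chloride | C[Si](C)(C)C[Mg]Cl | starting material
13 | ethylene oxide | C1CO1 | starting material
14 | (trimethylsilyl)methylcopper (MgBrCl complex) | C[Si](C)(C)C[Cu] | intermediate
15 | methyl (2Z,6E,10Z)-11-cuprio-2,6-dimethyl-10-[(trimethylsilyl)methyl]undeca-2,6,10-trienoate | [Cu]/C=C(C[Si](C)(C)C)/CC/C=C(\C)CC/C=C(/C)C(=O)OC | intermediate
16 | methyl (2Z,6E,10Z)-13-hydroxy-2,6-dimethyl-10-[(trimethylsilyl)methyl]trideca-2,6,10-trienoate | OCC/C=C(C[Si](C)(C)C)/CC/C=C(\C)CC/C=C(/C)C(=O)OC | intermediate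
17 | methyl (2Z,6E,10Z)-2,6-dimethyl-13-[(methylsulfonyl)oxy]-10-[(trimethylsilyl)methyl]trideca-2,6,10-trienoate | CS(=O)(=O)OCC/C=C(C[Si](C)(C)C)/CC/C=C(\C)CC/C=C(/C)C(=O)OC | intermediate
18 | methyl (2Z,6E,10Z)-13-chloro-2,6-dimethyl-10-[(trimethylsilyl)methyl]trideca-2,6,10-trienoate | ClCC/C=C(C[Si](C)(C)C)/CC/C=C(\C)CC/C=C(/C)C(=O)OC | intermediate
19 | (2Z,6E,10Z)-13-chloro-2,6-dimethyl-10-[(trimethylsilyl)methyl]trideca-2,6,10-trien-1-ol | ClCC/C=C(C[Si](C)(C)C)/CC/C=C(\C)CC/C=C(/C)CO | intermediate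
20 | [(2S,3R)-3-{(3E,7Z)-10-chloro-3-methyl-7-[(trimethylsilyl)methyl]deca-3,7-dien-1-yl}-2-methyloxiran-2-yl]methanol | ClCC/C=C(C[Si](C)(C)C)/CC/C=C(\C)CC[C@H]1O[C@@]1(C)CO | intermediate
21 | tert-butyl{[(2S,3R)-3-{(3E,7Z)-10-chloro-3-methyl-7-[(trimethylsilyl)methyl]deca-3,7-dien-1-yl}-2-methyloxiran-2-yl]methoxy}dimethylsilane | ClCC/C=C(C[Si](C)(C)C)/CC/C=C(\C)CC[C@H]1O[C@@]1(C)CO[Si](C)(C)C(C)(C)C | intermediate
22 | (1R,2R,4aS,5R,8aS)-1-({[tert-butyl(dimethyl)silyl]oxy}methyl)-5-(2-chloroethyl)-1,4a-dimethyl-6-methylidenedecahydronaphthalen-2-ol | C=C1CC[C@@H]2[C@](C)(CO[Si](C)(C)C(C)(C)C)[C@H](O)CC[C@@]2(C)[C@@H]1CCCl | intermediate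
23 | O-[(1R,2R,4aS,5R,8aS)-1-({[tert-butyl(dimethyl)silyl]oxy}methyl)-5-(2-chloroethyl)-1,4a-dimethyl-6-methylidenedecahydronaphthalen-2-yl] O-phenyl carbonothioate | C=C1CC[C@@H]2[C@](C)(CO[Si](C)(C)C(C)(C)C)[C@H](OC(=S)Oc3ccccc3)CC[C@@]2(C)[C@@H]1CCCl | intermediate
24 | tert-butyl{[(1R,4aS,5R,8aS)-5-(2-chloroethyl)-1,4a-dimethyl-6-methylidenedecahydronaphthalen-1-yl]methoxy}dimethylsilane | C=C1CC[C@@H]2[C@](C)(CO[Si](C)(C)C(C)(C)C)CCC[C@@]2(C)[C@@H]1CCCl | intermediate
25 | tert-butyl{[(1R,4aS,5R,8aS)-5-(2-iodoethyl)-1,4a-dimethyl-6-methylidenedecahydronaphthalen-1-yl]methoxy}dimethylsilane | C=C1CC[C@@H]2[C@](C)(CO[Si](C)(C)C(C)(C)C)CCC[C@@]2(C)[C@@H]1CCI | intermediate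
26 | acetoxyacetyl chloride (2-chloro-2-oxoethyl acetate) | CC(=O)OCC(Cl)=O | starting material
27 | Meldrum's acid (2,2-dimethyl-1,3-dioxane-4,6-dione) | CC1(C)OC(=O)CC(=O)O1 | starting material
28 | 2-(2,2-dimethyl-4,6-dioxo-1,3-dioxan-5-ylidene)-2-hydroxyethyl acetate | CC(=O)OCC(O)=C1C(=O)OC(C)(C)OC1=O | intermediate
29 | 2-(trimethylsilyl)ethanol | C[Si](C)(C)CCO | starting material
30 | 2-(trimethylsilyl)ethyl 4-(acetyloxy)-3-oxobutanoate | CC(=O)OCC(=O)CC(=O)OCC[Si](C)(C)C | intermediate
31 | 2-(trimethylsilyl)ethyl (2E)-4-(acetyloxy)-3-{[(trifluoromethyl)sulfonyl]oxy}but-2-enoate | CC(=O)OC/C(OS(=O)(=O)C(F)(F)F)=C\C(=O)OCC[Si](C)(C)C | intermediate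
32 | {2-[(1R,4aS,5R,8aS)-5-({[tert-butyl(dimethyl)silyl]oxy}methyl)-5,8a-dimethyl-2-methylidenedecahydronaphthalen-1-yl]ethyl}(iodo)zinc | C=C1CC[C@@H]2[C@](C)(CO[Si](C)(C)C(C)(C)C)CCC[C@@]2(C)[C@@H]1CC[Zn]I | intermediate
33 | 2-(trimethylsilyl)ethyl (2Z)-3-[(acetyloxy)methyl]-5-[(1R,4aS,5R,8aS)-5-({[tert-butyl(dimethyl)silyl]oxy}methyl)-5,8a-dimethyl-2-methylidenedecahydronaphthalen-1-yl]pent-2-enoate | C=C1CC[C@@H]2[C@](C)(CO[Si](C)(C)C(C)(C)C)CCC[C@@]2(C)[C@@H]1CC/C(=C/C(=O)OCC[Si](C)(C)C)COC(C)=O | intermediate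
34 | (2Z)-3-[(acetyloxy)methyl]-5-[(1R,4aS,5R,8aS)-5-(hydroxymethyl)-5,8a-dimethyl-2-methylidenedecahydronaphthalen-1-yl]pent-2-enoic acid | C=C1CC[C@@H]2[C@](C)(CO)CCC[C@@]2(C)[C@@H]1CC/C(=C/C(=O)O)COC(C)=O | target

**Step count and risks**

Total step count: 19. Longest linear sequence: 16 steps (steps 1–14, 18 and 19).

Steps most likely to fail:

1. Step 6. The alkenylcopper is a weak nucleophile: it may be protonated on warming or fail to open ethylene oxide, and MgBrCl may divert the epoxide into a halohydrin. The fallback sets out from 11 and returns at 16. The carbocupration is run unchanged, but the alkenylcopper 15 is quenched with I2 (one equivalent per copper, −78 °C) to give, with retention, methyl (2Z,6E,10Z)-11-iodo-2,6-dimethyl-10-[(trimethylsilyl)methyl]undeca-2,6,10-trienoate F1. Stille coupling with tributyl(vinyl)stannane (Pd2(dba)3, AsPh3, CuI, NMP, 25 °C) gives methyl (2Z,6E,10Z)-2,6-dimethyl-10-[(trimethylsilyl)methyl]trideca-2,6,10,12-tetraenoate F2. 9-BBN adds to the terminal vinyl group only, giving methyl (2Z,6E,10Z)-13-(9-borabicyclo[3.3.1]nonan-9-yl)-2,6-dimethyl-10-[(trimethylsilyl)methyl]trideca-2,6,10-trienoate F3, which NaBO3·4H2O oxidises to 16.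

2. Step 18. Zerovalent palladium may ionise the allylic acetate of 31 or 33 (loss of acetate through a pi-allyl complex), and the alkylpalladium intermediate may undergo beta-hydride elimination instead of coupling. The fallback sets out from 25 and returns at 33. An iron-catalysed Kumada-type coupling replaces the palladium chemistry: 25 is converted with activated Mg in Et2O into {2-[(1R,4aS,5R,8aS)-5-({[tert-butyl(dimethyl)silyl]oxy}methyl)-5,8a-dimethyl-2-methylidenedecahydronaphthalen-1-yl]ethyl}magnesium iodide F4. This is added to 31 with Fe(acac)3 (cat.) in THF/NMP at −30 °C, where enol triflates of beta-keto esters couple stereoretentively and faster than Grignard attack on ester groups.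

3. Step 19. Under fluoride the liberated carboxylate, held cis to the acetoxymethyl group, may take over the acetyl group and lactonise to the butenolide, or the acetate may be cleaved by basic fluoride before the hindered silyl ether is gone. The fallback sets out from 28 and returns at 34; the carboxyl group is carried as a tert-butyl ester and freed without a basic carboxylate stage.
   - Heating 28 with tert-butanol (toluene, 90 °C) gives tert-butyl 4-(acetyloxy)-3-oxobutanoate F5.
   - DBU/Tf2O gives tert-butyl (2E)-4-(acetyloxy)-3-{[(trifluoromethyl)sulfonyl]oxy}but-2-enoate F6.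
   - Negishi coupling with 32 as in step 18 gives tert-butyl (2Z)-3-[(acetyloxy)methyl]-5-[(1R,4aS,5R,8aS)-5-({[tert-butyl(dimethyl)silyl]oxy}methyl)-5,8a-dimethyl-2-methylidenedecahydronaphthalen-1-yl]pent-2-enoate F7.
   - HF·pyridine in THF/pyridine removes the silyl ether to give tert-butyl (2Z)-3-[(acetyloxy)methyl]-5-[(1R,4aS,5R,8aS)-5-(hydroxymethyl)-5,8a-dimethyl-2-methylidenedecahydronaphthalen-1-yl]pent-2-enoate F8.
   - Me3SiOTf/2,6-lutidine (CH2Cl2, 0 °C) expels 2-methylpropene to give trimethylsilyl (2Z)-3-[(acetyloxy)methyl]-5-[(1R,4aS,5R,8aS)-5,8a-dimethyl-2-methylidene-5-{[(trimethylsilyl)oxy]methyl}decahydronaphthalen-1-yl]pent-2-enoate F9, which a pH 4 work-up hydrolyses to 34.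

**Further compounds**

F1 | step 6 | methyl (2Z,6E,10Z)-11-iodo-2,6-dimethyl-10-[(trimethylsilyl)methyl]undeca-2,6,10-trienoate | I/C=C(C[Si](C)(C)C)/CC/C=C(\C)CC/C=C(/C)C(=O)OC
F2 | step 6 | methyl (2Z,6E,10Z)-2,6-dimethyl-10-[(trimethylsilyl)methyl]trideca-2,6,10,12-tetraenoate | C=C/C=C(C[Si](C)(C)C)/CC/C=C(\C)CC/C=C(/C)C(=O)OC
F3 | step 6 | methyl (2Z,6E,10Z)-13-(9-borabicyclo[3.3.1]nonan-9-yl)-2,6-dimethyl-10-[(trimethylsilyl)methyl]trideca-2,6,10-trienoate | B1(CC/C=C(C[Si](C)(C)C)/CC/C=C(\C)CC/C=C(/C)C(=O)OC)C2CCCC1CCC2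
F4 | step 18 | {2-[(1R,4aS,5R,8aS)-5-({[tert-butyl(dimethyl)silyl]oxy}methyl)-5,8a-dimethyl-2-methylidenedecahydronaphthalen-1-yl]ethyl}magnesium iodide | C=C1CC[C@@H]2[C@](C)(CO[Si](C)(C)C(C)(C)C)CCC[C@@]2(C)[C@@H]1CC[Mg]I
F5 | step 19 | tert-butyl 4-(acetyloxy)-3-oxobutanoate | CC(=O)OCC(=O)CC(=O)OC(C)(C)C
F6 | step 19 | tert-butyl (2E)-4-(acetyloxy)-3-{[(trifluoromethyl)sulfonyl]oxy}but-2-enoate | CC(=O)OC/C(OS(=O)(=O)C(F)(F)F)=C\C(=O)OC(C)(C)C
F7 | step 19 | tert-butyl (2Z)-3-[(acetyloxy)methyl]-5-[(1R,4aS,5R,8aS)-5-({[tert-butyl(dimethyl)silyl]oxy}methyl)-5,8a-dimethyl-2-methylidenedecahydronaphthalen-1-yl]pent-2-enoate | C=C1CC[C@@H]2[C@](C)(CO[Si](C)(C)C(C)(C)C)CCC[C@@]2(C)[C@@H]1CC/C(=C/C(=O)OC(C)(C)C)COC(C)=O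
F8 | step 19 | tert-butyl (2Z)-3-[(acetyloxy)methyl]-5-[(1R,4aS,5R,8aS)-5-(hydroxymethyl)-5,8a-dimethyl-2-methylidenedecahydronaphthalen-1-yl]pent-2-enoate | C=C1CC[C@@H]2[C@](C)(CO)CCC[C@@]2(C)[C@@H]1CC/C(=C/C(=O)OC(C)(C)C)COC(C)=O
F9 | step 19 | trimethylsilyl (2Z)-3-[(acetyloxy)methyl]-5-[(1R,4aS,5R,8aS)-5,8a-dimethyl-2-methylidene-5-{[(trimethylsilyl)oxy]methyl}decahydronaphthalen-1-yl]pent-2-enoate | C=C1CC[C@@H]2[C@](C)(CO[Si](C)(C)C)CCC[C@@]2(C)[C@@H]1CC/C(=C/C(=O)O[Si](C)(C)C)COC(C)=O
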